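## Structural features

The target is a chalcone. Its ring A is a phloroglucinol-type benzene ring fused to a dihydrofuran, giving a 2,3-dihydrobenzofuran with free hydroxyls at C4 and C6. The (E)-4-hydroxycinnamoyl group (ring B and the enone) sits at C5 between those hydroxyls, and a 2-hydroxypropan-2-yl group sits at C2. C2 is the only stereocentre and is (S). Its neighbours are the C3 methylene and a carbinol carbon with two identical methyl groups, so no stereocentre stands next to it and it must be set by a reagent or catalyst. Three parts are fragile. In the 2′,6′-dihydroxychalcone either phenol beside the ketone can add to the enone and close a flavanone under acid or base. The aromatic ring is very electron-rich. The tertiary carbinol next to the ring oxygen can ionise, leading to elimination or ring expansion to a chromanol. The real difficulties are the absolute configuration of an isolated stereocentre and the placing of the acyl group at C5 rather than at the electronically similar C7. C3 is an unsubstituted benzylic CH2 and C2 is an ether CH. This is the pattern left when a carbene carbon on the arene (future C3) inserts into a C–H bond of an ArO–CH2 group (future C2), and the key step uses this to form C2–C3 and close the dihydrofuran. The 1,3,5-oxygenation maps onto 2,4,6-trihydroxybenzaldehyde, whose formyl carbon becomes C3.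

## Logic of the disconnections

**19 ⇒ 18.** The cuts are the three aryl O–CH2 acetal bonds and the carbinol O–Si bond. The two phenols flanking the ketone are what make 19 prone to cyclise, so they are uncovered last, together with the other hydroxyls. Every earlier step then handles a fully masked enone. The forward step must use acid mild and brief enough that neither flavanone closure nor ionisation of the tertiary carbinol begins.

**18 ⇒ 12 + 15.** The cut is the C5–C(=O) bond. In 12, C5 lies between two acetal-protected oxygens, which is the best site on the ring for a carbanion (16). The N-methoxy-N-methylamide function of 15 accepts an aryl anion only once (through 17). The gain is convergence: ring B and the enone arrive in one piece, and 12 carries no carbonyl. The forward step must deprotonate C5 and not C7 or C3, add 1,2 to the amide, and keep the (E)-alkene.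

**15 ⇒ 13 + 14.** The cut is the Cα=Cβ double bond. A phosphonate olefination gives the alkene and the amide in one step from two catalogue compounds. The only demand is (E)-selectivity.

**12 ⇒ 10 (through 11).** The cut is the O4–CH2 acetal bond; in the forward sense the O4–Si bond is broken and replaced. The steps on either side ask opposite things of the O4 substituent. The ring closure needs a group with no C–H near the carbene carbon, while the metalation needs a lithium-coordinating acetal. Only this one group is exchanged; the para acetal and the carbinol silyl ether pass through unchanged from 6 to 18. The forward step needs fluoride to cleave the aryl O–Si bond and spare the tertiary alkyl O–Si bond.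

**10 ⇒ 8 (through 9).** The cut is the C2–C3 bond. It removes the ring and the only stereocentre at once and leads back to an achiral aldehyde derivative with a simple ether side chain. The forward step must choose one enantiotopic hydrogen of the O–CH2 group, must find no other reachable C–H bond, and must meet no free O–H.

**8 ⇒ 6 + 7.** The cut is the C=N bond. The hydrazone is the stable, storable source of the carbene. The forward condensation must run without added acid on a hindered aldehyde.

**6 ⇒ 4 (through 5).** The cuts are the two O–Si bonds. The phenol needs a base-stable group with silicon in the 1,5 position, and the carbinol needs an acid-labile cap that lasts to the end. The forward step must silylate each hydroxyl with the right silicon group without touching the acetal.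

**4 ⇒ 2 + 3.** The cut is the aryl O–CH2 bond. The side chain with its tertiary carbinol comes complete from 3. The forward step needs attack at the CH2 end of 3 and a stop after one of the two equivalent phenols has reacted.

**2 ⇒ 1.** The cut is the O–CH2 acetal bond on the para oxygen. It leads to a commercial trihydroxy aldehyde. The forward step needs selectivity for the para hydroxyl over the two ortho hydroxyls.

## Other disconnections considered

**Alternative 1:** The cut is C4–C5, so ring A is built last from a poly-β-carbonyl chain on a preformed chiral dihydrofuran, A1. In the forward step, base forms the enolate of the methylene between the two ketones of A1. This attacks the ring ester carbon (Claisen, Dieckmann-type), and the six-membered trione enolises to the aromatic ring, giving A2. One acetal then has to be removed.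
- In its favour: the acyl group is at C5 by construction, so the C5 versus C7 question never arises. On this point it is better than the chosen plan. It also needs no cryogenic organometallic step.
- Against it: A1 is a polycarbonyl compound with an enone. O-acylation to a pyranone, Michael addition and other aldol modes would compete.
- Against it: the base can also deprotonate the ring CH2 that is γ to the ester. The resulting dienolate can expel the ring oxygen, which would open the dihydrofuran and destroy the stereocentre.
- Comparison: the last acid step on A2 meets the same flavanone hazard as step 9, so the two plans are equal there. The mechanism is an ionic condensation, against a radical C–H functionalisation. A1 must carry the stereocentre from a chiral building block through several C–C bond formations, so its preparation alone would probably exceed the eight linear steps of the chosen route.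

**Alternative 2:** The cut is O1–C2. In the forward step the allylic carbonate A3 ionises on zerovalent palladium bearing a C2-symmetric diphosphine from trans-1,2-diaminocyclohexane. One of the two equivalent phenols attacks the internal allyl terminus and gives A4.
- In its favour: this type of ring closure is a well-established way to 2-isopropenyl-dihydrobenzofurans. The symmetric resorcinol removes any regiochemical question. (E)/(Z) mixtures converge through the π-allyl complex. A4 already has a free 4-OH ready for the acetal. On precedent for this exact ring type it is the equal of the chosen plan.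
- Against it: A3 needs C-alkylation of a phloroglucinol monoether between two hydroxyls, where O-alkylation and polyalkylation compete, plus an allylic oxidation.
- Against it: A4 still needs Markovnikov hydration of the isopropenyl group (Mukaiyama hydration), exchange of benzyl for an acetal before the enone exists, and silylation.
- Comparison: both plans set the same single stereocentre under catalyst control, here by ionic π-allyl chemistry and in the chosen plan by a radical process. The chosen route should be shorter by at least three steps.

**Alternative 3:** The cuts are C3–C3a and O1–C7a. In the forward step A5 and A6 combine under Pd(OAc)2, a phosphine, norbornene and Cs2CO3 (Catellani reaction). The aryl–norbornyl palladacycle opens the epoxide at its CH2 end, norbornene is extruded, and the alkoxide closes the ring at the ipso carbon. The product A7 is identical with 12.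
- In its favour: two bonds form in one step. The stereocentre comes unchanged from A6, so enantiopurity does not depend on a selective step; on stereochemical security it is better than the chosen plan. A7 would be reached in about four steps, against six for 12, so it is also better on step economy.
- Against it: A5 has two open ortho positions, so a second ortho alkylation can compete with ipso closure. Each ortho C–H is flanked by a meta acetal, which hinders palladation. The hindered epoxide may rearrange to a carbonyl compound under the conditions.
- Comparison: the benzene ring is bought, as in the chosen plan. The mechanism is two-electron palladium chemistry with a transient mediator. The chosen plan is preferred because its ring closure has only one reachable C–H bond and does not depend on controlling mono- versus di-functionalisation of a symmetric arene.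

Key step: step 5

Remark on the chemistry: which antipode of the cobalt ligand leads to (S)-10 cannot be predicted with certainty and is assumed to be fixed by a first small-scale run. Compounds 13 and 14 are taken as catalogue chemicals.

## Route

Step 1
Reactants: 1 2,4,6-trihydroxybenzaldehyde
Product: 2 2,6-dihydroxy-4-(methoxymethoxy)benzaldehyde
Conditions: MOMCl (1.0 equiv), i-Pr2NEt (1.1 equiv), THF, 0 °C
Reagents that add atoms: chloromethyl methyl ether, COCCl
Why: Williamson-type O-alkylation (acetal formation); with one equivalent of a weak amine base only the 4-OH is ionised, being the most acidic phenol (para to the formyl group, not hydrogen-bonded), while the ortho phenols are less acidic and one is tied into the hydrogen bond to the carbonyl, so one equivalent of the chloride should stop at the mono-ether.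

Step 2
Reactants: 2 2,6-dihydroxy-4-(methoxymethoxy)benzaldehyde; 3 isobutylene oxide (2,2-dimethyloxirane)
Product: 4 2-hydroxy-6-(2-hydroxy-2-methylpropoxy)-4-(methoxymethoxy)benzaldehyde
Conditions: 3 (1.3 equiv), K2CO3 (0.5 equiv), DMF, 80 °C, sealed tube
Reagents that add atoms: none
Why: Base-mediated SN2 opening of the epoxide at its unhindered CH2 end by the phenoxide, the base being regenerated when the tertiary alkoxide is reprotonated; the two ortho phenols are equivalent, and once one is alkylated the other is held in the hydrogen bond to the aldehyde, which should stop the reaction at mono-alkylation.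

Step 3
Reactants: 4 2-hydroxy-6-(2-hydroxy-2-methylpropoxy)-4-(methoxymethoxy)benzaldehyde
Product: 6 4-(methoxymethoxy)-2-[2-methyl-2-(triethylsilyloxy)propoxy]-6-(triisopropylsilyloxy)benzaldehyde, via aryl triisopropylsilyl ether 5 (not isolated)
Conditions: TIPSOTf (1.05 equiv), 2,6-lutidine (3 equiv), CH2Cl2, −78 → −20 °C; then TESOTf (1.2 equiv), −78 °C
Reagents that add atoms: triisopropylsilyl trifluoromethanesulfonate, CC(C)[Si](OS(=O)(=O)C(F)(F)F)(C(C)C)C(C)C; triethylsilyl trifluoromethanesulfonate, CC[Si](CC)(CC)OS(=O)(=O)C(F)(F)F
Why: Silyl ether formation with silyl triflates; the bulky triisopropylsilyl triflate takes the phenol and leaves the hindered tertiary alcohol, which the smaller triethylsilyl triflate then caps in the same flask; the low temperature protects the aryl MOM acetal, which silyl triflate and pyridine bases attack only on warming.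

Step 4
Reactants: 6 4-(methoxymethoxy)-2-[2-methyl-2-(triethylsilyloxy)propoxy]-6-(triisopropylsilyloxy)benzaldehyde; 7 p-toluenesulfonyl hydrazide
Product: 8 N'-[(E)-{4-(methoxymethoxy)-2-[2-methyl-2-(triethylsilyloxy)propoxy]-6-(triisopropylsilyloxy)phenyl}methylidene]-4-methylbenzenesulfonohydrazide
Conditions: 7 (1.05 equiv), MeOH/THF, rt → 40 °C
Reagents that add atoms: none
Why: Condensation of the aldehyde with the sulfonyl hydrazide to the (E)-hydrazone; no acid is added, so the acetal and both silyl ethers survive, and the doubly ortho-substituted, electron-rich aldehyde may need the gentle warming.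

Step 5
Reactants: 8 N'-[(E)-{4-(methoxymethoxy)-2-[2-methyl-2-(triethylsilyloxy)propoxy]-6-(triisopropylsilyloxy)phenyl}methylidene]-4-methylbenzenesulfonohydrazide
Product: 10 (S)-6-(methoxymethoxy)-2-[2-(triethylsilyloxy)propan-2-yl]-4-(triisopropylsilyloxy)-2,3-dihydrobenzofuran, via aryldiazomethane 9 (not isolated)
Conditions: Cs2CO3 (2 equiv), [Co(Por*)] (divalent cobalt, 5 mol %; Por* = 5,15-bis(3,5-di-tert-butylphenyl)-10,20-bis[2,6-bis(2,2-dimethylcyclopropanecarboxamido)phenyl]porphyrinate, the antipode that delivers (S)), 1,4-dioxane, 60 °C
Reagents that add atoms: none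
Why: Cs2CO3 removes the sulfonamide proton of 8 and the salt loses p-toluenesulfinate on warming (Bamford–Stevens reaction), releasing the aryldiazomethane 9 slowly. The divalent cobalt porphyrin, a metal-centred radical, takes up 9 with loss of N2 and forms a benzylic radical bound to trivalent cobalt at the future C3. This radical removes a hydrogen atom from the ArO–CH2 group by 1,5-hydrogen atom transfer through a six-membered transition state, and the α-oxy radical then attacks the cobalt-bound carbon in a homolytic substitution that forms C2–C3, closes the dihydrofuran in the 5-exo-tet mode and returns the divalent cobalt catalyst. The closest known reaction type is the enantioselective intramolecular C–H alkylation of ortho-alkoxyaryl diazomethanes made in situ from tosylhydrazones under cobalt metalloradical (or dirhodium) catalysis, which gives 2-substituted 2,3-dihydrobenzofurans. The C2 stereocentre is under catalyst control alone: the amide-walled chiral pocket of the porphyrin decides which enantiotopic hydrogen is removed and holds the short-lived radical so that the C–C bond forms on the same face, a net replacement of the pro-S hydrogen. The step also needs site selectivity, and the substrate secures it: the O–CH2 group carries the only C–H bonds in the 1,5 position and they are weakened by the adjacent oxygen, whereas the other ortho oxygen has silicon at that position (its isopropyl C–H bonds lie one atom further and are hindered) and the para acetal is out of reach. The silylated carbinol offers no O–H for insertion or for protonation of 9. Carbonate in an aprotic solvent should leave the aryl silyl ether, the triethylsilyl ether and the acetal intact, and the slow release of 9 keeps azine formation low.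

Step 6
Reactants: 10 (S)-6-(methoxymethoxy)-2-[2-(triethylsilyloxy)propan-2-yl]-4-(triisopropylsilyloxy)-2,3-dihydrobenzofuran
Product: 12 (S)-4,6-bis(methoxymethoxy)-2-[2-(triethylsilyloxy)propan-2-yl]-2,3-dihydrobenzofuran, via phenoxide 11 (not isolated)
Conditions: TBAF (1.05 equiv), THF, −20 → 0 °C; then i-Pr2NEt (3 equiv), MOMCl (2 equiv), 0 °C → rt
Reagents that add atoms: chloromethyl methyl ether, COCCl
Why: Fluoride-induced desilylation followed by Williamson-type acetal formation in the same flask; the aryl O–Si bond should cleave much faster than the hindered tertiary alkyl O–Si bond because phenoxide is the better leaving group, and phenoxide 11 is alkylated directly; the amine scavenges acid from any hydrolysed chloride, so the triethylsilyl ether and C2 are not touched.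

Step 7
Reactants: 13 4-(methoxymethoxy)benzaldehyde; 14 diethyl [2-(methoxy(methyl)amino)-2-oxoethyl]phosphonate
Product: 15 (E)-N-methoxy-3-[4-(methoxymethoxy)phenyl]-N-methylprop-2-enamide
Conditions: NaH (1.1 equiv), THF, 0 °C → rt
Reagents that add atoms: none
Why: Horner–Wadsworth–Emmons olefination; the stabilised phosphonate anion should give the (E)-alkene, and the acetal is inert to the base.

Step 8
Reactants: 12 (S)-4,6-bis(methoxymethoxy)-2-[2-(triethylsilyloxy)propan-2-yl]-2,3-dihydrobenzofuran; 15 (E)-N-methoxy-3-[4-(methoxymethoxy)phenyl]-N-methylprop-2-enamide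
Product: 18 (S,E)-1-{4,6-bis(methoxymethoxy)-2-[2-(triethylsilyloxy)propan-2-yl]-2,3-dihydrobenzofuran-5-yl}-3-[4-(methoxymethoxy)phenyl]prop-2-en-1-one, via aryllithium 16 (not isolated), via lithium carbinolamine adduct 17 (not isolated)
Conditions: n-BuLi (1.15 equiv), THF, 0 °C, 1 h; then 15 (1.2 equiv), −78 → 0 °C; sat. aq NH4Cl
Reagents that add atoms: none
Why: Directed ortho-metalation followed by Weinreb ketone synthesis; C5 is the only position flanked by two lithium-chelating MOM ethers (C7 has one MOM ether and the ring oxygen, which is shielded by the C2 substituent), and aryllithium 16 adds to the amide carbonyl to give the chelated adduct 17, which cannot add a second time and collapses to the enone on quenching; 1,2-addition is expected for an aryllithium and the (E)-alkene is not touched.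

Step 9
Reactants: 18 (S,E)-1-{4,6-bis(methoxymethoxy)-2-[2-(triethylsilyloxy)propan-2-yl]-2,3-dihydrobenzofuran-5-yl}-3-[4-(methoxymethoxy)phenyl]prop-2-en-1-one
Product: 19 (S,E)-1-[4,6-dihydroxy-2-(2-hydroxypropan-2-yl)-2,3-dihydrobenzofuran-5-yl]-3-(4-hydroxyphenyl)prop-2-en-1-one
Conditions: 3 M aq HCl/MeOH (1:5), rt (40 °C if slow), stopped at full conversion
Reagents that add atoms: none
Why: Acid-catalysed solvolysis of the three MOM acetals and the silyl ether; the two acetals beside the ketone should leave first and the ring B acetal last, and the reaction is stopped at that point because longer exposure would favour oxa-Michael closure to the flavanone; the C2 stereocentre is not involved.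

## Compound list

1 | 2,4,6-trihydroxybenzaldehyde | O=Cc1c(O)cc(O)cc1O | starting material
2 | 2,6-dihydroxy-4-(methoxymethoxy)benzaldehyde | O=Cc1c(O)cc(OCOC)cc1O | intermediate
3 | isobutylene oxide (2,2-dimethyloxirane) | CC1(C)CO1 | starting material
4 | 2-hydroxy-6-(2-hydroxy-2-methylpropoxy)-4-(methoxymethoxy)benzaldehyde | O=Cc1c(O)cc(OCOC)cc1OCC(C)(C)O | intermediate
5 | 2-(2-hydroxy-2-methylpropoxy)-4-(methoxymethoxy)-6-(triisopropylsilyloxy)benzaldehyde | O=Cc1c(O[Si](C(C)C)(C(C)C)C(C)C)cc(OCOC)cc1OCC(C)(C)O | intermediate (not isolated)
6 | 4-(methoxymethoxy)-2-[2-methyl-2-(triethylsilyloxy)propoxy]-6-(triisopropylsilyloxy)benzaldehyde | O=Cc1c(O[Si](C(C)C)(C(C)C)C(C)C)cc(OCOC)cc1OCC(C)(C)O[Si](CC)(CC)CC | intermediate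
7 | p-toluenesulfonyl hydrazide | Cc1ccc(cc1)S(=O)(=O)NN | starting material
8 | N'-[(E)-{4-(methoxymethoxy)-2-[2-methyl-2-(triethylsilyloxy)propoxy]-6-(triisopropylsilyloxy)phenyl}methylidene]-4-methylbenzenesulfonohydrazide | Cc1ccc(cc1)S(=O)(=O)N/N=C/c1c(O[Si](C(C)C)(C(C)C)C(C)C)cc(OCOC)cc1OCC(C)(C)O[Si](CC)(CC)CC | intermediate
9 | 2-(diazomethyl)-5-(methoxymethoxy)-1-[2-methyl-2-(triethylsilyloxy)propoxy]-3-(triisopropylsilyloxy)benzene | [N-]=[N+]=Cc1c(O[Si](C(C)C)(C(C)C)C(C)C)cc(OCOC)cc1OCC(C)(C)O[Si](CC)(CC)CC | intermediate (not isolated)
10 | (S)-6-(methoxymethoxy)-2-[2-(triethylsilyloxy)propan-2-yl]-4-(triisopropylsilyloxy)-2,3-dihydrobenzofuran | CC(C)(O[Si](CC)(CC)CC)[C@@H]1Cc2c(O[Si](C(C)C)(C(C)C)C(C)C)cc(OCOC)cc2O1 | intermediate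
11 | (S)-6-(methoxymethoxy)-2-[2-(triethylsilyloxy)propan-2-yl]-2,3-dihydrobenzofuran-4-ol (present in the flask as its tetrabutylammonium phenoxide) | CC(C)(O[Si](CC)(CC)CC)[C@@H]1Cc2c(O)cc(OCOC)cc2O1 | intermediate (not isolated)
12 | (S)-4,6-bis(methoxymethoxy)-2-[2-(triethylsilyloxy)propan-2-yl]-2,3-dihydrobenzofuran | CC(C)(O[Si](CC)(CC)CC)[C@@H]1Cc2c(OCOC)cc(OCOC)cc2O1 | intermediate
13 | 4-(methoxymethoxy)benzaldehyde | O=Cc1ccc(OCOC)cc1 | starting material
14 | diethyl [2-(methoxy(methyl)amino)-2-oxoethyl]phosphonate | CCOP(=O)(CC(=O)N(C)OC)OCC | starting material
15 | (E)-N-methoxy-3-[4-(methoxymethoxy)phenyl]-N-methylprop-2-enamide | CON(C)C(=O)/C=C/c1ccc(OCOC)cc1 | intermediate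
16 | {(S)-4,6-bis(methoxymethoxy)-2-[2-(triethylsilyloxy)propan-2-yl]-2,3-dihydrobenzofuran-5-yl}lithium | CC(C)(O[Si](CC)(CC)CC)[C@@H]1Cc2c(OCOC)c([Li])c(OCOC)cc2O1 | intermediate (not isolated)
17 | lithium (E)-1-{(S)-4,6-bis(methoxymethoxy)-2-[2-(triethylsilyloxy)propan-2-yl]-2,3-dihydrobenzofuran-5-yl}-1-[methoxy(methyl)amino]-3-[4-(methoxymethoxy)phenyl]prop-2-en-1-olate (both epimers at the new carbon) | CC(C)(O[Si](CC)(CC)CC)[C@@H]1Cc2c(OCOC)c(C(O[Li])(N(C)OC)/C=C/c3ccc(OCOC)cc3)c(OCOC)cc2O1 | intermediate (not isolated)
18 | (S,E)-1-{4,6-bis(methoxymethoxy)-2-[2-(triethylsilyloxy)propan-2-yl]-2,3-dihydrobenzofuran-5-yl}-3-[4-(methoxymethoxy)phenyl]prop-2-en-1-one | CC(C)(O[Si](CC)(CC)CC)[C@@H]1Cc2c(OCOC)c(C(=O)/C=C/c3ccc(OCOC)cc3)c(OCOC)cc2O1 | intermediate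
19 | (S,E)-1-[4,6-dihydroxy-2-(2-hydroxypropan-2-yl)-2,3-dihydrobenzofuran-5-yl]-3-(4-hydroxyphenyl)prop-2-en-1-one | CC(C)(O)[C@@H]1Cc2c(cc(O)c(C(=O)/C=C/c3ccc(O)cc3)c2O)O1 | target

## Step count and least certain steps

Total step count: 9. Longest linear sequence: 8 (steps 1 to 6, 8 and 9); step 7 is a one-step side branch.

**Step 5 (key step).** The diazo compound 9 is doubly ortho-substituted and electron-rich, so its capture by cobalt may be slow and carbene dimerisation to the azine may take over. The hydrogen donor is a neopentyl-type CH2 beside a bulky quaternary carbon and not a benzylic group, so hydrogen abstraction may be slow and the pocket may distinguish the two enantiotopic hydrogens poorly. The fallback makes the C2–C3 bond as a double bond and sets the stereocentre by hydrogenation. It sets out from 2 and comes back at 12.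
- Ethyl bromoacetate and K2CO3 in DMF at 90 °C (O-alkylation then intramolecular aldol condensation, Rap–Stoermer type) should give ethyl 4-hydroxy-6-(methoxymethoxy)benzofuran-2-carboxylate F1.
- MOMCl and i-Pr2NEt would give ethyl 4,6-bis(methoxymethoxy)benzofuran-2-carboxylate F2.
- Excess MeMgBr would give 2-[4,6-bis(methoxymethoxy)benzofuran-2-yl]propan-2-ol F3.
- TESOTf and 2,6-lutidine at −78 °C would give {[2-(4,6-bis(methoxymethoxy)benzofuran-2-yl)propan-2-yl]oxy}triethylsilane F4.
- Enantioselective hydrogenation of the furan C2=C3 bond of F4 with Ru(cod)(2-methylallyl)2, the chiral N-heterocyclic carbene from SINpEt·HBF4 and KOt-Bu, under H2 should then lead to 12.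

**Step 8.** Deprotonation may occur at C7 instead of C5, or at benzylic C3 with opening of the dihydrofuran by β-elimination of the phenoxide. The doubly flanked anion may also transfer to the amide slowly. The fallback fixes the site of the anion with a halogen placed under phenol direction. It sets out from 11, isolated as the phenol by aqueous work-up after the fluoride stage of step 6, and comes back at 16.
- NBS with catalytic i-Pr2NH in CH2Cl2 at −78 → 0 °C (amine-mediated ortho-bromination of a phenol) should give (S)-5-bromo-6-(methoxymethoxy)-2-[2-(triethylsilyloxy)propan-2-yl]-2,3-dihydrobenzofuran-4-ol F5.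
- MOMCl and i-Pr2NEt would give (S)-{[2-(5-bromo-4,6-bis(methoxymethoxy)-2,3-dihydrobenzofuran-2-yl)propan-2-yl]oxy}triethylsilane F6.
- Bromine–lithium exchange with n-BuLi in THF at −78 °C would give 16, which is acylated with 15 as in step 8.

**Step 9.** The freed 2′,6′-dihydroxychalcone may close to the flavanone by oxa-Michael addition during the time the slowest acetal (on ring B) needs. Prolonged acid may also ionise the tertiary carbinol. The fallback lowers the acid dose by changing the ring B protecting group. It sets out from 12 and 14 and comes back at 19.
- Olefination of commercial 4-(tetrahydro-2H-pyran-2-yloxy)benzaldehyde with 14 (NaH, THF) would give (E)-N-methoxy-N-methyl-3-[4-(tetrahydro-2H-pyran-2-yloxy)phenyl]prop-2-enamide F7.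
- Acylation of 16 (from 12 as in step 8) with F7 would give (E)-1-{(S)-4,6-bis(methoxymethoxy)-2-[2-(triethylsilyloxy)propan-2-yl]-2,3-dihydrobenzofuran-5-yl}-3-[4-(tetrahydro-2H-pyran-2-yloxy)phenyl]prop-2-en-1-one F8, as a pair of epimers at the acetal carbon.
- The tetrahydropyranyl ether, the silyl ether and the two ketone-flanked acetals of F8 should all fall under much milder and shorter acid treatment (0.5 M HCl in MeOH, 0 °C → rt), giving 19.

**Step 1.** Alkylation may run on to the bis-ether, because the first ortho phenol is only moderately less reactive than the para phenol. The fallback protects two phenols and later removes the ortho acetal selectively. It sets out from 1 and comes back at 4.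
- MOMCl (2.2 equiv) and i-Pr2NEt should stop cleanly at 2-hydroxy-4,6-bis(methoxymethoxy)benzaldehyde F9, because the last phenol is locked in the hydrogen bond to the aldehyde.
- Alkylation of F9 with 3 (K2CO3, DMF, 80 °C) would give 2-(2-hydroxy-2-methylpropoxy)-4,6-bis(methoxymethoxy)benzaldehyde F10.
- Chelation-assisted cleavage of the acetal ortho to the formyl group (MgBr2·OEt2 in Et2O/CH2Cl2, or dilute HCl in MeOH at rt) should leave the para acetal and give 4.

## Further compounds

F1 | step 5 | ethyl 4-hydroxy-6-(methoxymethoxy)benzofuran-2-carboxylate | CCOC(=O)c1cc2c(O)cc(OCOC)cc2o1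
F2 | step 5 | ethyl 4,6-bis(methoxymethoxy)benzofuran-2-carboxylate | CCOC(=O)c1cc2c(OCOC)cc(OCOC)cc2o1
F3 | step 5 | 2-[4,6-bis(methoxymethoxy)benzofuran-2-yl]propan-2-ol | CC(C)(O)c1cc2c(OCOC)cc(OCOC)cc2o1
F4 | step 5 | {[2-(4,6-bis(methoxymethoxy)benzofuran-2-yl)propan-2-yl]oxy}triethylsilane | CC(C)(O[Si](CC)(CC)CC)c1cc2c(OCOC)cc(OCOC)cc2o1
F5 | step 8 | (S)-5-bromo-6-(methoxymethoxy)-2-[2-(triethylsilyloxy)propan-2-yl]-2,3-dihydrobenzofuran-4-ol | CC(C)(O[Si](CC)(CC)CC)[C@@H]1Cc2c(O)c(Br)c(OCOC)cc2O1
F6 | step 8 | (S)-{[2-(5-bromo-4,6-bis(methoxymethoxy)-2,3-dihydrobenzofuran-2-yl)propan-2-yl]oxy}triethylsilane | CC(C)(O[Si](CC)(CC)CC)[C@@H]1Cc2c(OCOC)c(Br)c(OCOC)cc2O1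
F7 | step 9 | (E)-N-methoxy-N-methyl-3-[4-(tetrahydro-2H-pyran-2-yloxy)phenyl]prop-2-enamide | CON(C)C(=O)/C=C/c1ccc(OC2CCCCO2)cc1
F8 | step 9 | (E)-1-{(S)-4,6-bis(methoxymethoxy)-2-[2-(triethylsilyloxy)propan-2-yl]-2,3-dihydrobenzofuran-5-yl}-3-[4-(tetrahydro-2H-pyran-2-yloxy)phenyl]prop-2-en-1-one | CC(C)(O[Si](CC)(CC)CC)[C@@H]1Cc2c(OCOC)c(C(=O)/C=C/c3ccc(OC4CCCCO4)cc3)c(OCOC)cc2O1
F9 | step 1 | 2-hydroxy-4,6-bis(methoxymethoxy)benzaldehyde | O=Cc1c(O)cc(OCOC)cc1OCOC
F10 | step 1 | 2-(2-hydroxy-2-methylpropoxy)-4,6-bis(methoxymethoxy)benzaldehyde | O=Cc1c(OCOC)cc(OCOC)cc1OCC(C)(C)O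
A1 | alternative 1 | methyl (S)-5-(2-hydroxypropan-2-yl)-2-{(E)-6-[4-(methoxymethoxy)phenyl]-2,4-dioxohex-5-en-1-yl}-4,5-dihydrofuran-3-carboxylate | CC(C)(O)[C@@H]1CC(C(=O)OC)=C(CC(=O)CC(=O)/C=C/c2ccc(OCOC)cc2)O1
A2 | alternative 1 | (S,E)-1-[4,6-dihydroxy-2-(2-hydroxypropan-2-yl)-2,3-dihydrobenzofuran-5-yl]-3-[4-(methoxymethoxy)phenyl]prop-2-en-1-one | CC(C)(O)[C@@H]1Cc2c(cc(O)c(C(=O)/C=C/c3ccc(OCOC)cc3)c2O)O1
A3 | alternative 2 | (E)-4-[4-(benzyloxy)-2,6-dihydroxyphenyl]-2-methylbut-2-en-1-yl methyl carbonate | COC(=O)OC/C(C)=C/Cc1c(O)cc(OCc2ccccc2)cc1O
A4 | alternative 2 | (S)-6-(benzyloxy)-2-(prop-1-en-2-yl)-2,3-dihydrobenzofuran-4-ol | C=C(C)[C@@H]1Cc2c(O)cc(OCc3ccccc3)cc2O1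
A5 | alternative 3 | 1-iodo-3,5-bis(methoxymethoxy)benzene | COCOc1cc(I)cc(OCOC)c1
A6 | alternative 3 | (S)-triethyl{[2-(oxiran-2-yl)propan-2-yl]oxy}silane | CC(C)(O[Si](CC)(CC)CC)[C@@H]1CO1
A7 | alternative 3 | (S)-4,6-bis(methoxymethoxy)-2-[2-(triethylsilyloxy)propan-2-yl]-2,3-dihydrobenzofuran | CC(C)(O[Si](CC)(CC)CC)[C@@H]1Cc2c(OCOC)cc(OCOC)cc2O1
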